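Germacrane numbering is used throughout (ring C1–C10, C14 on C10, C15 on C4, C11–C13 on C7), also for the open-chain precursors; α/β refer to the usual germacranolide drawing with H-7 α.

## Structural features

The target is a germacranolide: a ten-membered carbocycle trans-fused across C6–C7 to an α-methyl-γ-butyrolactone (O on C6, C7–C11–C12(=O), C13 on C11), with a 2-(acetoxymethyl)acrylate on O-8 and a free primary allylic alcohol at C15. Both ring alkenes are trisubstituted: C1=C10 is E, and C4=C5 has C3 and C6 on opposite sides (ring-trans), which is formally Z only because C15 carries oxygen. Four contiguous stereocentres, C6 (R), C7 (R), C8 (S) and C11 (S), stand next to each other: H-6 β, H-7 α, O-8 α and CH3-13 α, so O-6/C11 and C11/O-8 are both trans on the ring and C13 is trans to C8 on the lactone. The fragile parts are the (E,E)-cyclodeca-1,5-diene (Cope rearrangement on heating, transannular cyclisation with acid), the acrylate with its allylic acetate (Michael and SN2′ acceptor, base-labile), and any 8α-hydroxy-12,6-olide, which can translactonise to O-8 under base. The real difficulty is closing the strained ten-membered ring with both alkene geometries defined while setting the C6/C7/C8 triad; the acylation and oxidation-level changes are routine by comparison. The key step exploits the array O–C6–C7–C11(C13)–C12: once the lactone is traced back to a C6 carbinol beside a C7 isopropenyl group and C4=C5 is drawn as C4≡C5, C6 is a propargylic carbinol next to an allyl-derived carbon, the retron of a [2,3]-Wittig shift. The O-6/C12 connection of the lactone then reappears as the ether bridge of a 13-membered ring.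

## Logic of the disconnections

37 ⇒ 36 ⇒ 32 + 35. The O15–Si bond and the C8–O acyl bond are cut last-in, first-out, so that the electrophilic side chain is exposed only to one mild fluoride step. This reduces the target to a protected core and a three-carbon acid. It demands acylation of a hindered secondary alcohol without a strongly nucleophilic medium, and a C15 protecting group that outlasts removal of the C8 silyl ether (31 ⇒ 32); hence TBDPS on O-15 against TBS on O-8.

31 ⇒ 30 ⇒ 28 ⇒ 26. The lactone C12–O6 bond and the C12 oxidation level are removed, then the C12–O bond itself, which leaves an isopropenyl group on C7 and a free C6 carbinol. C11 is not cut but relegated to a thermodynamic equilibration. The forward steps demand hydroboration of the 1,1-disubstituted alkene only, oxidation of the primary alcohol in the presence of the secondary allylic one, and a clear thermodynamic preference for the 11α-methyl epimer.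

26 ⇒ 25 ⇒ 24 ⇒ 22. The C4–C15 bond is cut (hydroxymethyl transfer to an alkenyl iodide), then C4–I and C5–H are taken back to the C4≡C5 alkyne. This removes C15 and the second trisubstituted alkene at once. It demands a trans-addition across the alkyne steered by O-6, so that C3 and C6 end up on opposite sides.

22 ⇒ 20 (strategic). The C6–C7 bond is cut and O-6 is reconnected to C12. The ten-membered carbocycle becomes a 13-membered ether that is far easier to close, and the stereocentres C6 and C7 are traded for one E alkene and the existing C8 centre. The forward step demands selective deprotonation at C6, a [2,3] rather than a [1,2] shift, and face control by C8.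

20 ⇒ 19 ⇒ 18 ⇒ 17. The O–C6 ether bond is cut to an allylic alkoxide at O-12 and a propargylic bromide at C6. This opens the ring to a linear C12 chain. It demands an O-12 protecting group orthogonal to the C8 silyl ether and to a propargylic bromide (PMB), and high dilution in the closure.

17 ⇒ 15 ⇒ 14 ⇒ 11 + 12. C5–C6 is cut to an acetylide and formaldehyde, and C1–C2 to an alkenyl iodide and a homopropargylic zinc reagent. This splits the chain into a chiral C7 unit and an achiral C4 unit. It demands retention of the E geometry in the sp2–sp3 coupling and a capped alkyne (the nucleophile must be an alkylzinc, not an alkynylzinc).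

11 ⇒ 9 ⇒ 8 ⇒ 6 + 7. C10–C14 and C1–I are cut by retro-carbometalation, then C8–C9 by retro-propargylation. All chirality is thereby reduced to one catalyst-controlled addition to an achiral enal. It demands high enantioselectivity on a β,β-disubstituted enal.

6 ⇒ 4 ⇒ 3 ⇒ 1. The C7–C8 (formyl) bond and the C11–C13 bond are cut back to a three-carbon alkyne. The forward demand is the E geometry (C13 cis to the future C8) and a formyl group on the unmethylated alkene carbon.

35 ⇒ 34 ⇒ 33. The acetate and the ethyl ester are cut to a commercial hydroxy ester.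

## Other disconnections considered

Alternative 1: The cut is the C5–C10 σ bond read in reverse: the ring-trans C4=C5 and the E C10=C1 alkenes are taken as the ends of a hexatriene, so that the ten-membered ring of the triene lactone A1 is hidden in the trans-fused decalin of the eudesma-1,3-dienolide A2. Forward, irradiation of A2 at 254 nm at low temperature would open the cyclohexadiene by a six-electron conrotatory electrocyclic reaction. The trans ring fusion would translate into the two required alkene geometries, with an extra cis C2=C3 bond that then has to be saturated (diimide) to reach the silyl-protected germacranolide A5. In its favour: no entropically difficult cyclisation, both trisubstituted alkenes fixed by orbital symmetry, and C6, C7, C11 and the lactone available from an abundant eudesmanolide. Against it here: the opening is reversible (a photostationary mixture, with thermal disrotatory reclosure of the triene), and A2 needs oxygen at C8α and at C15, positions that are unfunctionalised in the available eudesmanolides. The reduction must also pick the disubstituted alkene among three in a molecule prone to Cope rearrangement. Comparison: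
- Structure: A1 already carries the lactone, C11 and C15 and is ahead of 22; here the alternative is better.
- Mechanism: both key steps are pericyclic, but the Wittig shift is driven to completion by alkoxide formation whereas the photoreaction stops at an equilibrium, which favours the chosen plan.
- Step economy: about four steps after the key step against eleven here (better), but the remote oxidations needed for A2 should cost more than the twelve steps to 20, so the total is at best equal.

Alternative 2: The cut is C7–C8. The aldehyde–butenolide A4 would be treated with SmI2, HMPA and t-BuOH. Single-electron reduction of the C8 aldehyde gives a ketyl radical that adds to C7 of the α-methylbutenolide (10-exo-trig), and the samarium enolate formed after a second electron transfer is protonated at C11 to give the 8-hydroxy lactone A3. In its favour: one step would make the ring and three stereocentres (C7, C8, C11) from the single centre C6 of A4, with the lactone and both alkenes in place beforehand. A3 also has a free C8 hydroxyl and a single silyl ether, so acylation and desilylation finish the synthesis without differentiating protecting groups; in this respect the alternative is better than the chosen plan. Against it: the ketyl can instead be reduced to the alcohol or couple to a pinacol, or the butenolide can be reduced on its own. Only the folding of an open chain with two E alkenes decides the configurations at C7 and C8, and the β,γ-unsaturated aldehyde of A4 isomerises easily into conjugation. Comparison: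
- Structure: A3 is much more advanced than 22.
- Mechanism: a stepwise radical/anionic sequence setting three centres under kinetic control of a flexible chain is less predictable than a concerted shift in a preformed ring whose two new centres are tied to one alkene geometry and one existing centre.
- Step economy: the alternative would be shorter overall if its closure worked; the chosen plan is preferred only because its ring closure is judged more dependable.

Alternative 3: The cut is C1–C2. In the iodo diene lactone A6, 9-BBN would add to the terminal C2=C3 vinyl group to put boron on C2. Pd(dppf)Cl2 with AsPh3 and aqueous Cs2CO3 would then couple this alkylborane with the C1 alkenyl iodide (B-alkyl Suzuki–Miyaura macrocyclisation) to give A5. In its favour: an sp2–sp3 coupling of broad generality, both alkene geometries fixed in A6, all four stereocentres and the lactone present, and the lactone acting as a turn element. A5 is three steps from the target and carries a triethylsilyl/TBS pair that is easier to differentiate than the TBS/TBDPS pair of 31; on both counts the alternative is better. Against it: the vinyl group belongs to a 2-substituted 1,3-diene, so clean 1,2-hydroboration at C2 beside an alkenyl iodide is not assured. Reductive elimination must form a strained (E,E)-cyclodecadiene from an eleven-membered palladacycle, where protodeboronation, β-hydride elimination and dimerisation compete. A6 also needs four contiguous stereocentres built by acyclic stereocontrol. Comparison: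
- Structure: A5 corresponds to 31, so the ring would be closed on a more complete molecule.
- Mechanism: the coupling must pay the full strain of the ten-membered ring in the organometallic step, while the chosen plan closes a nearly strain-free 13-membered ether first and lets a sigmatropic shift contract it.
- Step economy: fewer steps after ring closure (better), more before it, roughly equal overall.

Key step: step 13

Assumption: the (S)-configured phosphoric acid is taken to direct the allenylboronate to the Si face of enal 6, as this catalyst family does with aryl aldehydes; if the sense were opposite, the (R)-acid would be used with no other change.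

Remark on the five-carbon electrophile: the enal must carry CHO on the unmethylated alkene carbon. The 2-methyl enal that SeO2 oxidation of prenyl acetate delivers has CHO next to the methyl group; propargylation of it would put the methyl on C7 and give a vinyl instead of an isopropenyl group after the shift. The enal is therefore built from propargyl alcohol. The zinc partner in the C1–C2 coupling is a homopropargylic alkylzinc with a silyl-capped alkyne, not an alkynylzinc.

## Route

Step 1
Reactants: 1 prop-2-yn-1-ol
Product: 3 (E)-3-iodo-2-methylprop-2-en-1-ol, via alkenylalane 2 (not isolated)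
Conditions: AlMe3 (3 equiv), Cp2ZrCl2 (0.25 equiv), CH2Cl2, 0 °C → rt; then I2, THF, −30 → 0 °C
Reagents that add atoms: trimethylaluminium, C[Al](C)C; iodine, II
Why: Zirconium-catalysed syn-methylalumination (Negishi carboalumination) puts CH3 on the internal and aluminium on the terminal alkyne carbon, and iodinolysis with retention gives the E iodide. This fixes the later C7=C11 geometry with C13 cis to the carbon that will bear C8.

Step 2
Reactants: 3 (E)-3-iodo-2-methylprop-2-en-1-ol
Product: 4 1-({[(2E)-3-iodo-2-methylprop-2-en-1-yl]oxy}methyl)-4-methoxybenzene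
Conditions: NaH, PMBCl, Bu4NI (cat.), THF/DMF, 0 °C → rt
Reagents that add atoms: 4-methoxybenzyl chloride, COc1ccc(CCl)cc1
Why: Williamson etherification of the primary alkoxide. PMB is chosen because it can later be removed oxidatively beside the silyl ether and a propargylic bromide.

Step 3
Reactants: 4 1-({[(2E)-3-iodo-2-methylprop-2-en-1-yl]oxy}methyl)-4-methoxybenzene
Product: 6 (2E)-4-(4-methoxybenzyloxy)-3-methylbut-2-enal, via alkenyllithium 5 (not isolated)
Conditions: t-BuLi (2.1 equiv), Et2O, −78 °C; then DMF, −78 → 0 °C
Reagents that add atoms: N,N-dimethylformamide, CN(C)C=O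
Why: Iodine–lithium exchange is faster than any attack on the benzyl ether and the alkenyllithium keeps its geometry; formylation with DMF gives the E enal with CHO on the unmethylated carbon (future C8 on C7).

Step 4
Reactants: 6 (2E)-4-(4-methoxybenzyloxy)-3-methylbut-2-enal; 7 4,4,5,5-tetramethyl-2-(propa-1,2-dien-1-yl)-1,3,2-dioxaborolane
Product: 8 (4S,5E)-7-(4-methoxybenzyloxy)-6-methylhept-5-en-1-yn-4-ol
Conditions: 7 (1.5 equiv), (S)-TRIP [(S)-3,3′-bis(2,4,6-triisopropylphenyl)-1,1′-binaphthalene-2,2′-diyl hydrogen phosphate] (5 mol%), 4 Å MS, toluene, −20 °C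
Reagents that add atoms: none
Why: Chiral-phosphoric-acid-catalysed propargylboration: the allenylboronate adds through a closed six-membered SE2′ transition state and gives only the homopropargylic alcohol. The (S)-acid should shield the Re face of the hydrogen-bonded aldehyde, so Si-face attack sets C8 as S.

Step 5
Reactants: 8 (4S,5E)-7-(4-methoxybenzyloxy)-6-methylhept-5-en-1-yn-4-ol
Product: 9 tert-butyl{[(4S,5E)-7-(4-methoxybenzyloxy)-6-methylhept-5-en-1-yn-4-yl]oxy}dimethylsilane
Conditions: TBSCl, imidazole, DMF, rt
Reagents that add atoms: tert-butyldimethylsilyl chloride, CC(C)(C)[Si](C)(C)Cl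
Why: Standard silylation of a secondary alcohol. The bulky, non-coordinating silyl ether is inert to organolithium, hydride and aluminium reagents and later serves as the controlling substituent at C8.

Step 6
Reactants: 9 tert-butyl{[(4S,5E)-7-(4-methoxybenzyloxy)-6-methylhept-5-en-1-yn-4-yl]oxy}dimethylsilane
Product: 11 tert-butyl{[(1E,4S,5E)-1-iodo-7-(4-methoxybenzyloxy)-2,6-dimethylhepta-1,5-dien-4-yl]oxy}dimethylsilane, via alkenylalane 10 (not isolated)
Conditions: AlMe3 (2.5 equiv), Cp2ZrCl2 (0.2 equiv), CH2Cl2, 0 °C → rt; then I2, THF, −30 °C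
Reagents that add atoms: trimethylaluminium, C[Al](C)C; iodine, II
Why: Second Negishi carboalumination: syn addition with aluminium at the terminus and iodinolysis with retention give the E-configured C10=C1 iodide with C14 in place. The ethers and the trisubstituted alkene are inert.

Step 7
Reactants: 11 tert-butyl{[(1E,4S,5E)-1-iodo-7-(4-methoxybenzyloxy)-2,6-dimethylhepta-1,5-dien-4-yl]oxy}dimethylsilane; 12 (4-bromobut-1-yn-1-yl)trimethylsilane
Product: 14 (5E,8S,9E)-8-(tert-butyldimethylsilyloxy)-11-(4-methoxybenzyloxy)-6,10-dimethyl-1-(trimethylsilyl)undeca-5,9-dien-1-yne, via alkylzinc bromide 13 (not isolated)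
Conditions: 12, Zn dust, LiCl, THF, 50 °C; then 11, PdCl2(dppf) (5 mol%), THF, rt → 40 °C
Reagents that add atoms: none
Why: Zinc insertion gives a homopropargylic alkylzinc that undergoes Negishi sp2–sp3 coupling with retention of the alkene geometry, forming C1–C2. The wide bite angle of dppf favours reductive elimination over β-hydride elimination, and the silyl cap prevents metalation of the alkyne.

Step 8
Reactants: 14 (5E,8S,9E)-8-(tert-butyldimethylsilyloxy)-11-(4-methoxybenzyloxy)-6,10-dimethyl-1-(trimethylsilyl)undeca-5,9-dien-1-yne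
Product: 15 (5E,8S,9E)-8-(tert-butyldimethylsilyloxy)-11-(4-methoxybenzyloxy)-6,10-dimethylundeca-5,9-dien-1-yne
Conditions: K2CO3, MeOH, rt
Reagents that add atoms: none
Why: Methanolysis of the alkynyl C–Si bond by catalytic methoxide; the silyl and benzyl ethers are unaffected.

Step 9
Reactants: 15 (5E,8S,9E)-8-(tert-butyldimethylsilyloxy)-11-(4-methoxybenzyloxy)-6,10-dimethylundeca-5,9-dien-1-yne
Product: 17 (6E,9S,10E)-9-(tert-butyldimethylsilyloxy)-12-(4-methoxybenzyloxy)-7,11-dimethyldodeca-6,10-dien-2-yn-1-ol, via lithium acetylide 16 (not isolated)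
Conditions: n-BuLi, THF, −78 °C; then (CH2O)n, −78 °C → rt
Reagents that add atoms: formaldehyde (as paraformaldehyde), C=O
Why: Deprotonation of the terminal alkyne, the only acidic C–H under these conditions, and addition of the acetylide to formaldehyde install C6 as the propargylic carbinol.

Step 10
Reactants: 17 (6E,9S,10E)-9-(tert-butyldimethylsilyloxy)-12-(4-methoxybenzyloxy)-7,11-dimethyldodeca-6,10-dien-2-yn-1-ol
Product: 18 (6E,9S,10E)-1-bromo-9-(tert-butyldimethylsilyloxy)-12-(4-methoxybenzyloxy)-7,11-dimethyldodeca-6,10-dien-2-yne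
Conditions: CBr4, PPh3, 2,6-lutidine, CH2Cl2, 0 °C
Reagents that add atoms: carbon tetrabromide, BrC(Br)(Br)Br
Why: Appel bromination under nearly neutral conditions turns the primary propargylic alcohol into the SN2 electrophile; lutidine buffers traces of HBr so that the silyl and PMB ethers survive.

Step 11
Reactants: 18 (6E,9S,10E)-1-bromo-9-(tert-butyldimethylsilyloxy)-12-(4-methoxybenzyloxy)-7,11-dimethyldodeca-6,10-dien-2-yne
Product: 19 (2E,4S,6E)-12-bromo-4-(tert-butyldimethylsilyloxy)-2,6-dimethyldodeca-2,6-dien-10-yn-1-ol
Conditions: DDQ, CH2Cl2/pH 7 buffer (10:1), 0 °C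
Reagents that add atoms: none
Why: Oxidative cleavage of the electron-rich benzyl ether by hydride abstraction; the bromide, silyl ether, alkyne and unactivated alkenes should not react with DDQ under buffered conditions.

Step 12
Reactants: 19 (2E,4S,6E)-12-bromo-4-(tert-butyldimethylsilyloxy)-2,6-dimethyldodeca-2,6-dien-10-yn-1-ol
Product: 20 (3E,5S,7E)-5-(tert-butyldimethylsilyloxy)-3,7-dimethyl-1-oxacyclotrideca-3,7-dien-11-yne
Conditions: NaH (5 equiv), THF, 45 °C, slow addition of 19 (final 0.002 M)
Reagents that add atoms: none
Why: Intramolecular Williamson etherification (13-membered ring, exo-tet displacement at the unhindered propargylic carbon). Slow addition keeps the alkoxide dilute so that cyclisation outpaces oligomerisation, and the alkyne and two E alkenes leave the chain few unproductive conformations.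

Step 13
Reactants: 20 (3E,5S,7E)-5-(tert-butyldimethylsilyloxy)-3,7-dimethyl-1-oxacyclotrideca-3,7-dien-11-yne
Product: 22 (1S,6E,9S,10S)-9-(tert-butyldimethylsilyloxy)-7-methyl-10-(prop-1-en-2-yl)cyclodec-6-en-2-yn-1-ol [germacrane numbering: 6S,7S,8S; 6α-OH; H-7 α; 8α-OTBS], via C6-lithiated ether 21 (not isolated)
Conditions: n-BuLi (1.2 equiv), THF (0.01 M), −78 °C; then AcOH, −78 °C
Reagents that add atoms: none
Why: n-BuLi removes a proton from C6, the only carbon that is both propargylic and α to oxygen, and carbanion 21 attacks C7 on the face of the allyl unit from which the O–C12 bond departs, a concerted suprafacial [2,3]-sigmatropic (Wittig) shift through a five-membered envelope (C6, O, C12, C11, C7). The closest known reaction type is the [2,3]-Wittig ring contraction of macrocyclic allyl propargyl ethers to cycloalkynols. The ten-membered ring is closed transannularly inside the 13-membered ring by the new C6–C7 bond (contraction by the three atoms O, C12 and C11, which become the alkoxide and the isopropenyl group), so the entropic cost was paid in step 12 and the strain is paid by the change from carbanion to alkoxide. C7 is controlled by C8: because the alkene is E, C13 is cis to C8 and allylic 1,3-strain keeps H-8 in the alkene plane, the C9 tether must lie on the face reached by C6, and the silyloxy group therefore lies on the other face, which makes C11 and O-8 trans. C6 is controlled relative to C7 by the E geometry together with an exo (pseudo-equatorial) alkynyl arm in the envelope, which should give the 6,7-trans (anti) alcohol. The step needs deprotonation at C6 and not at C12 (secured by the higher acidity of the propargylic position), a [2,3] and not a [1,2] shift (secured by −78 °C and the lithium counter-ion), and no silyl shift from O-8 to the new alkoxide (secured by the cold acidic quench).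

Step 14
Reactants: 22 (1S,6E,9S,10S)-9-(tert-butyldimethylsilyloxy)-7-methyl-10-(prop-1-en-2-yl)cyclodec-6-en-2-yn-1-ol
Product: 24 8α-(tert-butyldimethylsilyloxy)-4-iodo-15-norgermacra-1(10)E,4Z,11-trien-6α-ol (I cis to C6; C3 and C6 on opposite sides), via cyclic alkenylaluminate 23 (not isolated)
Conditions: NaAlH2(OCH2CH2OMe)2 (3 equiv), THF, 0 °C → rt; EtOAc; then I2, THF, −78 → −20 °C
Reagents that add atoms: iodine, II
Why: The C6 alkoxide binds aluminium and delivers hydride intramolecularly to C5 (trans-hydroalumination), which gives a five-membered oxa-aluminacycle with aluminium on C4; iodinolysis with retention places iodine on C4 cis to C6, so C3 and C6 are on opposite sides of the new alkene. The silyl ether and the isolated alkenes are inert to the aluminate.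

Step 15
Reactants: 24 8α-(tert-butyldimethylsilyloxy)-4-iodo-15-norgermacra-1(10)E,4Z,11-trien-6α-ol
Product: 25 8α-(tert-butyldimethylsilyloxy)germacra-1(10)E,4Z,11-triene-6α,15-diol
Conditions: Bu3SnCH2OH (2 equiv), Pd2(dba)3 (5 mol%), P(2-furyl)3 (20 mol%), CuI (20 mol%), NMP, 50 °C
Reagents that add atoms: (tributylstannyl)methanol, CCCC[Sn](CCCC)(CCCC)CO
Why: Stille coupling with retention at the alkenyl carbon; the hydroxymethyl group is transferred from tin in preference to butyl. CuI with a weakly donating phosphine should allow a temperature below the onset of Cope rearrangement of the 1,5-diene.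

Step 16
Reactants: 25 8α-(tert-butyldimethylsilyloxy)germacra-1(10)E,4Z,11-triene-6α,15-diol
Product: 26 8α-(tert-butyldimethylsilyloxy)-15-(tert-butyldiphenylsilyloxy)germacra-1(10)E,4Z,11-trien-6α-ol
Conditions: TBDPSCl (1.05 equiv), imidazole, CH2Cl2, −20 → 0 °C
Reagents that add atoms: tert-butyldiphenylsilyl chloride, CC(C)(C)[Si](Cl)(c1ccccc1)c1ccccc1
Why: Sterically selective silylation of the primary allylic alcohol over the hindered secondary C6 alcohol. TBDPS is chosen because it must outlast cleavage of the C8 TBS ether.

Step 17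
Reactants: 26 8α-(tert-butyldimethylsilyloxy)-15-(tert-butyldiphenylsilyloxy)germacra-1(10)E,4Z,11-trien-6α-ol
Product: 28 8α-(tert-butyldimethylsilyloxy)-15-(tert-butyldiphenylsilyloxy)germacra-1(10)E,4Z-diene-6α,12-diol (C11 epimers), via C12 alkylborane 27 (not isolated)
Conditions: 9-BBN (3 equiv), THF, 0 °C → rt; then H2O2, aq. NaHCO3, 0 °C → rt
Reagents that add atoms: hydrogen peroxide, OO
Why: 9-BBN hydroborates the 1,1-disubstituted isopropenyl alkene anti-Markovnikov far faster than the two trisubstituted ring alkenes, and buffered peroxide oxidation gives the primary C12 alcohol without base-induced silyl migration. C11 is formed without reliable control here and is set in step 19.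

Step 18
Reactants: 28 8α-(tert-butyldimethylsilyloxy)-15-(tert-butyldiphenylsilyloxy)germacra-1(10)E,4Z-diene-6α,12-diol (C11 epimers)
Product: 30 8α-(tert-butyldimethylsilyloxy)-15-(tert-butyldiphenylsilyloxy)germacra-1(10)E,4Z-dien-12,6α-olide (C11 epimers), via lactol 29 (not isolated)
Conditions: TEMPO (0.2 equiv), PhI(OAc)2 (2.5 equiv), CH2Cl2, rt
Reagents that add atoms: none
Why: Oxoammonium (TEMPO) oxidation is selective for the primary alcohol; the hydroxy aldehyde closes to the five-membered lactol, which is oxidised on to the lactone. The secondary allylic C6 hydroxyl is thereby consumed as the ring oxygen and the trans ring fusion follows from C6 and C7.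

Step 19
Reactants: 30 8α-(tert-butyldimethylsilyloxy)-15-(tert-butyldiphenylsilyloxy)germacra-1(10)E,4Z-dien-12,6α-olide (C11 epimers)
Product: 31 (11S)-8α-(tert-butyldimethylsilyloxy)-15-(tert-butyldiphenylsilyloxy)-11βH-germacra-1(10)E,4Z-dien-12,6α-olide
Conditions: t-BuOK (0.3 equiv), t-BuOH/THF, 0 °C → rt; then AcOH
Reagents that add atoms: none
Why: Reversible enolisation of the lactone with a hindered, non-nucleophilic alkoxide equilibrates C11. The epimer with C13 trans to the C7–C8 bond (11α-methyl, 11S) avoids the eclipsing interaction with C8 and its silyloxy group and should dominate at equilibrium.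

Step 20
Reactants: 31 (11S)-8α-(tert-butyldimethylsilyloxy)-15-(tert-butyldiphenylsilyloxy)-11βH-germacra-1(10)E,4Z-dien-12,6α-olide
Product: 32 8α-hydroxy-15-(tert-butyldiphenylsilyloxy)-11βH-germacra-1(10)E,4Z-dien-12,6α-olide
Conditions: HF·pyridine, pyridine, THF, 0 °C → rt
Reagents that add atoms: none
Why: Buffered HF·pyridine cleaves a TBS ether faster than the more acid-stable TBDPS ether. The medium is non-basic, which avoids migration of the lactone from O-6 to the freed O-8 and spares the acid-sensitive diene.

Step 21
Reactants: 33 ethyl 2-(hydroxymethyl)acrylate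
Product: 34 2-(hydroxymethyl)acrylic acid
Conditions: LiOH·H2O, THF/H2O, 0 °C; then 1 M HCl to pH 2
Reagents that add atoms: lithium hydroxide, [Li+].[OH-]
Why: Saponification of the ethyl ester at low temperature, where conjugate addition of hydroxide to the acrylate is slow.

Step 22
Reactants: 34 2-(hydroxymethyl)acrylic acid
Product: 35 2-(acetoxymethyl)acrylic acid
Conditions: AcCl (1.5 equiv), CH2Cl2, 0 °C → rt
Reagents that add atoms: acetyl chloride, CC(=O)Cl
Why: O-Acetylation of the primary allylic alcohol by the acid chloride; any mixed anhydride formed at the carboxyl group is hydrolysed in the aqueous work-up.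

Step 23
Reactants: 32 8α-hydroxy-15-(tert-butyldiphenylsilyloxy)-11βH-germacra-1(10)E,4Z-dien-12,6α-olide; 35 2-(acetoxymethyl)acrylic acid
Product: 36 8α-[2-(acetoxymethyl)acryloyloxy]-15-(tert-butyldiphenylsilyloxy)-11βH-germacra-1(10)E,4Z-dien-12,6α-olide
Conditions: 35 (3 equiv), EDC·HCl, DMAP (0.1 equiv), CH2Cl2, 0 °C
Reagents that add atoms: none
Why: Carbodiimide (Steglich) esterification of the secondary C8 alcohol with retention at C8. Only a catalytic amount of DMAP at 0 °C is used, to limit its addition to the acetoxymethyl acrylate.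

Step 24
Reactants: 36 8α-[2-(acetoxymethyl)acryloyloxy]-15-(tert-butyldiphenylsilyloxy)-11βH-germacra-1(10)E,4Z-dien-12,6α-olide
Product: 37 CNP0291063.1, (6R,7R,8S,11S)-8α-[2-(acetoxymethyl)acryloyloxy]-15-hydroxy-11βH-germacra-1(10)E,4Z-dien-12,6α-olide
Conditions: TBAF, AcOH (1:1), THF, 0 °C → rt
Reagents that add atoms: none
Why: Fluoride cleavage of the primary silyl ether buffered with acetic acid, so that neither the acetate, the acrylate nor the lactone meets a basic alkoxide.

## Compound list

1 | prop-2-yn-1-ol | C#CCO | starting material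
2 | dimethyl[(1E)-3-(dimethylalumanyloxy)-2-methylprop-1-en-1-yl]alumane | C[Al](C)OC/C(C)=C/[Al](C)C | intermediate
3 | (E)-3-iodo-2-methylprop-2-en-1-ol | OC/C(C)=C/I | intermediate
4 | 1-({[(2E)-3-iodo-2-methylprop-2-en-1-yl]oxy}methyl)-4-methoxybenzene | COc1ccc(COC/C(C)=C/I)cc1 | intermediate
5 | [(1E)-3-(4-methoxybenzyloxy)-2-methylprop-1-en-1-yl]lithium | COc1ccc(COC/C(C)=C/[Li])cc1 | intermediate
6 | (2E)-4-(4-methoxybenzyloxy)-3-methylbut-2-enal | COc1ccc(COC/C(C)=C/C=O)cc1 | intermediate
7 | 4,4,5,5-tetramethyl-2-(propa-1,2-dien-1-yl)-1,3,2-dioxaborolane | C=C=CB1OC(C)(C)C(C)(C)O1 | starting material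
8 | (4S,5E)-7-(4-methoxybenzyloxy)-6-methylhept-5-en-1-yn-4-ol | COc1ccc(COC/C(C)=C/[C@@H](O)CC#C)cc1 | intermediate
9 | tert-butyl{[(4S,5E)-7-(4-methoxybenzyloxy)-6-methylhept-5-en-1-yn-4-yl]oxy}dimethylsilane | COc1ccc(COC/C(C)=C/[C@@H](O[Si](C)(C)C(C)(C)C)CC#C)cc1 | intermediate
10 | [(1E,4S,5E)-4-(tert-butyldimethylsilyloxy)-7-(4-methoxybenzyloxy)-2,6-dimethylhepta-1,5-dien-1-yl]dimethylalumane | COc1ccc(COC/C(C)=C/[C@@H](O[Si](C)(C)C(C)(C)C)C/C(C)=C/[Al](C)C)cc1 | intermediate
11 | tert-butyl{[(1E,4S,5E)-1-iodo-7-(4-methoxybenzyloxy)-2,6-dimethylhepta-1,5-dien-4-yl]oxy}dimethylsilane | COc1ccc(COC/C(C)=C/[C@@H](O[Si](C)(C)C(C)(C)C)C/C(C)=C/I)cc1 | intermediate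
12 | (4-bromobut-1-yn-1-yl)trimethylsilane | C[Si](C)(C)C#CCCBr | starting material
13 | bromo[4-(trimethylsilyl)but-3-yn-1-yl]zinc | C[Si](C)(C)C#CCC[Zn]Br | intermediate
14 | (5E,8S,9E)-8-(tert-butyldimethylsilyloxy)-11-(4-methoxybenzyloxy)-6,10-dimethyl-1-(trimethylsilyl)undeca-5,9-dien-1-yne | COc1ccc(COC/C(C)=C/[C@@H](O[Si](C)(C)C(C)(C)C)C/C(C)=C/CCC#C[Si](C)(C)C)cc1 | intermediate
15 | (5E,8S,9E)-8-(tert-butyldimethylsilyloxy)-11-(4-methoxybenzyloxy)-6,10-dimethylundeca-5,9-dien-1-yne | COc1ccc(COC/C(C)=C/[C@@H](O[Si](C)(C)C(C)(C)C)C/C(C)=C/CCC#C)cc1 | intermediate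
16 | lithium acetylide of 15 | COc1ccc(COC/C(C)=C/[C@@H](O[Si](C)(C)C(C)(C)C)C/C(C)=C/CCC#C[Li])cc1 | intermediate
17 | (6E,9S,10E)-9-(tert-butyldimethylsilyloxy)-12-(4-methoxybenzyloxy)-7,11-dimethyldodeca-6,10-dien-2-yn-1-ol | COc1ccc(COC/C(C)=C/[C@@H](O[Si](C)(C)C(C)(C)C)C/C(C)=C/CCC#CCO)cc1 | intermediate
18 | (6E,9S,10E)-1-bromo-9-(tert-butyldimethylsilyloxy)-12-(4-methoxybenzyloxy)-7,11-dimethyldodeca-6,10-dien-2-yne | COc1ccc(COC/C(C)=C/[C@@H](O[Si](C)(C)C(C)(C)C)C/C(C)=C/CCC#CCBr)cc1 | intermediate
19 | (2E,4S,6E)-12-bromo-4-(tert-butyldimethylsilyloxy)-2,6-dimethyldodeca-2,6-dien-10-yn-1-ol | OC/C(C)=C/[C@@H](O[Si](C)(C)C(C)(C)C)C/C(C)=C/CCC#CCBr | intermediate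
20 | (3E,5S,7E)-5-(tert-butyldimethylsilyloxy)-3,7-dimethyl-1-oxacyclotrideca-3,7-dien-11-yne | O1C/C(C)=C/[C@@H](O[Si](C)(C)C(C)(C)C)C/C(C)=C/CCC#CC1 | intermediate
21 | 13-lithio derivative of 20 (lithium on germacrane C6) | O1C/C(C)=C/[C@@H](O[Si](C)(C)C(C)(C)C)C/C(C)=C/CCC#CC1[Li] | intermediate
22 | (1S,6E,9S,10S)-9-(tert-butyldimethylsilyloxy)-7-methyl-10-(prop-1-en-2-yl)cyclodec-6-en-2-yn-1-ol | CC(C)(C)[Si](C)(C)O[C@H]1C/C(C)=C/CCC#C[C@@H](O)[C@@H]1C(C)=C | intermediate
23 | sodium salt of the cyclic C4-alkenyl C6-alkoxy bis(2-methoxyethoxy)aluminate | CC(C)(C)[Si](C)(C)O[C@H]1C/C(C)=C/CC/C2=C/[C@@H](O[Al-]2(OCCOC)OCCOC)[C@@H]1C(C)=C.[Na+] | intermediate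
24 | 8α-(tert-butyldimethylsilyloxy)-4-iodo-15-norgermacra-1(10)E,4Z,11-trien-6α-ol | CC(C)(C)[Si](C)(C)O[C@H]1C/C(C)=C/CC/C(I)=C/[C@@H](O)[C@@H]1C(C)=C | intermediate
25 | 8α-(tert-butyldimethylsilyloxy)germacra-1(10)E,4Z,11-triene-6α,15-diol | CC(C)(C)[Si](C)(C)O[C@H]1C/C(C)=C/CC/C(CO)=C/[C@@H](O)[C@@H]1C(C)=C | intermediate
26 | 8α-(tert-butyldimethylsilyloxy)-15-(tert-butyldiphenylsilyloxy)germacra-1(10)E,4Z,11-trien-6α-ol | CC(C)(C)[Si](C)(C)O[C@H]1C/C(C)=C/CC/C(CO[Si](c2ccccc2)(c2ccccc2)C(C)(C)C)=C/[C@@H](O)[C@@H]1C(C)=C | intermediate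
27 | C12 B-alkyl-9-borabicyclo[3.3.1]nonane of 26 with O-6 as its 9-BBN borinate (C11 epimers) | CC(C)(C)[Si](C)(C)O[C@H]1C/C(C)=C/CC/C(CO[Si](c2ccccc2)(c2ccccc2)C(C)(C)C)=C/[C@@H](OB2C3CCCC2CCC3)[C@@H]1C(C)CB1C2CCCC1CCC2 | intermediate
28 | 8α-(tert-butyldimethylsilyloxy)-15-(tert-butyldiphenylsilyloxy)germacra-1(10)E,4Z-diene-6α,12-diol (C11 epimers) | CC(C)(C)[Si](C)(C)O[C@H]1C/C(C)=C/CC/C(CO[Si](c2ccccc2)(c2ccccc2)C(C)(C)C)=C/[C@@H](O)[C@@H]1C(C)CO | intermediate
29 | 12,6α-lactol of 28 (C11 and C12 epimers) | CC(C)(C)[Si](C)(C)O[C@H]1C/C(C)=C/CC/C(CO[Si](c3ccccc3)(c3ccccc3)C(C)(C)C)=C/[C@H]2OC(O)C(C)[C@H]12 | intermediate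
30 | 8α-(tert-butyldimethylsilyloxy)-15-(tert-butyldiphenylsilyloxy)germacra-1(10)E,4Z-dien-12,6α-olide (C11 epimers) | CC(C)(C)[Si](C)(C)O[C@H]1C/C(C)=C/CC/C(CO[Si](c3ccccc3)(c3ccccc3)C(C)(C)C)=C/[C@H]2OC(=O)C(C)[C@H]12 | intermediate
31 | (11S)-8α-(tert-butyldimethylsilyloxy)-15-(tert-butyldiphenylsilyloxy)-11βH-germacra-1(10)E,4Z-dien-12,6α-olide | CC(C)(C)[Si](C)(C)O[C@H]1C/C(C)=C/CC/C(CO[Si](c3ccccc3)(c3ccccc3)C(C)(C)C)=C/[C@H]2OC(=O)[C@@H](C)[C@H]12 | intermediate
32 | 8α-hydroxy-15-(tert-butyldiphenylsilyloxy)-11βH-germacra-1(10)E,4Z-dien-12,6α-olide | O[C@H]1C/C(C)=C/CC/C(CO[Si](c3ccccc3)(c3ccccc3)C(C)(C)C)=C/[C@H]2OC(=O)[C@@H](C)[C@H]12 | intermediate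
33 | ethyl 2-(hydroxymethyl)acrylate | C=C(CO)C(=O)OCC | starting material
34 | 2-(hydroxymethyl)acrylic acid | C=C(CO)C(=O)O | intermediate
35 | 2-(acetoxymethyl)acrylic acid | C=C(COC(C)=O)C(=O)O | intermediate
36 | 8α-[2-(acetoxymethyl)acryloyloxy]-15-(tert-butyldiphenylsilyloxy)-11βH-germacra-1(10)E,4Z-dien-12,6α-olide | C=C(COC(C)=O)C(=O)O[C@H]1C/C(C)=C/CC/C(CO[Si](c3ccccc3)(c3ccccc3)C(C)(C)C)=C/[C@H]2OC(=O)[C@@H](C)[C@H]12 | intermediate
37 | CNP0291063.1, (6R,7R,8S,11S)-8α-[2-(acetoxymethyl)acryloyloxy]-15-hydroxy-11βH-germacra-1(10)E,4Z-dien-12,6α-olide | C=C(COC(C)=O)C(=O)O[C@H]1C/C(C)=C/CC/C(CO)=C/[C@H]2OC(=O)[C@@H](C)[C@H]12 | target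

## Step count and least certain steps

Total step count: 24. Longest linear sequence: 22 steps (steps 1–20, 23 and 24); steps 21 and 22 make the side-chain acid.

Step 13 (key step). The most likely failure is erosion of the 6,7-diastereoselectivity: the alkynyl arm is part of the ring being formed, and a transition state with this arm endo, which the ring may accommodate more easily than an open-chain ether would, leads to the 6,7-cis carbinol. Partial silyl transfer from O-8 to the new alkoxide on warming is a second risk. Fallback from 20: the rearrangement is still used to close the ring and the mis-set carbinol is corrected afterwards. The 6-epimeric enynol F1 is subjected to Mitsunobu inversion with 4-nitrobenzoic acid (PPh3, DIAD) to give the 6α 4-nitrobenzoate F2, and methanolysis (K2CO3, MeOH) returns to 22.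

Step 12. Intermolecular etherification can outrun closure of the 13-membered ring, and the strongly basic allylic alkoxide can also isomerise the propargylic bromide towards an allene. The fallback from 17 reverses the roles of the two termini, so that a less basic propargylic alkoxide attacks an allylic chloride:
- 17 is protected at O-6 (3,4-dihydro-2H-pyran, PPTS) to give the tetrahydropyranyl ether F3.
- DDQ frees the allylic alcohol F4.
- MsCl/Et3N then LiCl gives the allylic chloride F5.
- PPTS in MeOH gives the chloro alcohol F6.
- Slow addition of F6 to EtMgBr in THF/HMPA closes the ring to 20.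

Step 19. The equilibrium at C11 may be incomplete or less one-sided than expected, because the preference rests only on the interaction of C13 with the C8 substituent across the five-membered ring. The fallback from 30 sets C11 kinetically instead:
- LiN(i-Pr)2 then PhSeBr gives the 11-phenylselanyl lactone F7.
- H2O2 eliminates the selenoxide to the 11(13)-methylene lactone F8.
- Conjugate reduction with NaBH4 in MeOH, with protonation of the enolate from the open face, returns to 31.

Step 20. Concurrent loss of the C15 silyl group, or incomplete cleavage at the hindered C8 position, is the likely problem, since the selectivity is only one of rate. Fallback from 31: both silyl ethers are removed with excess unbuffered HF·pyridine to give the 8α,15-diol F9, and the primary allylic hydroxyl alone is re-silylated (TBDPSCl, imidazole, −20 °C), which returns to 32.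

Step 23. The acylation of the hindered C8 hydroxyl may be slow, and the nucleophilic catalyst can attack the acetoxymethyl acrylate in an SN2′ sense with loss of acetate. The fallback from 32 builds the side chain on the substrate:
- Esterification with diethylphosphonoacetic acid (DCC) gives the phosphonoacetate F10.
- Horner–Wadsworth–Emmons reaction with aqueous formaldehyde and K2CO3 gives the 2-(hydroxymethyl)acrylate F11.
- Acetylation (Ac2O, pyridine) returns to 36.

Further compounds
F1 | step 13 | 6-epimer of 22 (6β-hydroxy; 6,7-cis) | CC(C)(C)[Si](C)(C)O[C@H]1C/C(C)=C/CCC#C[C@H](O)[C@@H]1C(C)=C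
F2 | step 13 | 4-nitrobenzoate of 22 (6α-acyloxy) | CC(C)(C)[Si](C)(C)O[C@H]1C/C(C)=C/CCC#C[C@@H](OC(=O)c2ccc(cc2)[N+](=O)[O-])[C@@H]1C(C)=C
F3 | step 12 | tetrahydropyranyl ether of 17 | COc1ccc(COC/C(C)=C/[C@@H](O[Si](C)(C)C(C)(C)C)C/C(C)=C/CCC#CCOC2CCCCO2)cc1
F4 | step 12 | (2E,4S,6E)-4-(tert-butyldimethylsilyloxy)-2,6-dimethyl-12-(oxan-2-yloxy)dodeca-2,6-dien-10-yn-1-ol | OC/C(C)=C/[C@@H](O[Si](C)(C)C(C)(C)C)C/C(C)=C/CCC#CCOC1CCCCO1
F5 | step 12 | allylic chloride of F4 | ClC/C(C)=C/[C@@H](O[Si](C)(C)C(C)(C)C)C/C(C)=C/CCC#CCOC1CCCCO1
F6 | step 12 | (6E,9S,10E)-12-chloro-9-(tert-butyldimethylsilyloxy)-7,11-dimethyldodeca-6,10-dien-2-yn-1-ol | ClC/C(C)=C/[C@@H](O[Si](C)(C)C(C)(C)C)C/C(C)=C/CCC#CCO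
F7 | step 19 | 11-(phenylselanyl) derivative of 30 | CC(C)(C)[Si](C)(C)O[C@H]1C/C(C)=C/CC/C(CO[Si](c3ccccc3)(c3ccccc3)C(C)(C)C)=C/[C@H]2OC(=O)C(C)([Se]c3ccccc3)[C@H]12
F8 | step 19 | 8α-(tert-butyldimethylsilyloxy)-15-(tert-butyldiphenylsilyloxy)germacra-1(10)E,4Z,11(13)-trien-12,6α-olide | CC(C)(C)[Si](C)(C)O[C@H]1C/C(C)=C/CC/C(CO[Si](c3ccccc3)(c3ccccc3)C(C)(C)C)=C/[C@H]2OC(=O)C(=C)[C@H]12
F9 | step 20 | 8α,15-dihydroxy-11βH-germacra-1(10)E,4Z-dien-12,6α-olide | O[C@H]1C/C(C)=C/CC/C(CO)=C/[C@H]2OC(=O)[C@@H](C)[C@H]12
F10 | step 23 | 8α-[2-(diethoxyphosphoryl)acetoxy]-15-(tert-butyldiphenylsilyloxy)-11βH-germacra-1(10)E,4Z-dien-12,6α-olide | CCOP(=O)(OCC)CC(=O)O[C@H]1C/C(C)=C/CC/C(CO[Si](c3ccccc3)(c3ccccc3)C(C)(C)C)=C/[C@H]2OC(=O)[C@@H](C)[C@H]12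
F11 | step 23 | 8α-[2-(hydroxymethyl)acryloyloxy]-15-(tert-butyldiphenylsilyloxy)-11βH-germacra-1(10)E,4Z-dien-12,6α-olide | C=C(CO)C(=O)O[C@H]1C/C(C)=C/CC/C(CO[Si](c3ccccc3)(c3ccccc3)C(C)(C)C)=C/[C@H]2OC(=O)[C@@H](C)[C@H]12
A1 | alternative 1 | 8α-(triethylsilyloxy)-15-(tert-butyldimethylsilyloxy)-11βH-germacra-1(10)E,2Z,4-trien-12,6α-olide (C4=C5 ring-trans) | CC[Si](CC)(CC)O[C@H]1C/C(C)=C/C=C\C(CO[Si](C)(C)C(C)(C)C)=C\[C@H]2OC(=O)[C@@H](C)[C@H]12
A2 | alternative 1 | 8α-(triethylsilyloxy)-15-(tert-butyldimethylsilyloxy)-5αH,11βH-eudesma-1,3-dien-12,6α-olide (trans-fused, 10β-methyl) | CC[Si](CC)(CC)O[C@H]1C[C@@]2(C)C=CC=C(CO[Si](C)(C)C(C)(C)C)[C@@H]2[C@H]3OC(=O)[C@@H](C)[C@H]13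
A3 | alternative 2 | 8α-hydroxy-15-(tert-butyldimethylsilyloxy)-11βH-germacra-1(10)E,4Z-dien-12,6α-olide | O[C@H]1C/C(C)=C/CC/C(CO[Si](C)(C)C(C)(C)C)=C/[C@H]2OC(=O)[C@@H](C)[C@H]12
A4 | alternative 2 | (5R)-5-[(1Z,5E)-2-{[(tert-butyldimethylsilyl)oxy]methyl}-6-methyl-8-oxoocta-1,5-dien-1-yl]-3-methylfuran-2(5H)-one | O=CC/C(C)=C/CC/C(CO[Si](C)(C)C(C)(C)C)=C/[C@H]1OC(=O)C(C)=C1
A5 | alternative 3 | 8α-(triethylsilyloxy)-15-(tert-butyldimethylsilyloxy)-11βH-germacra-1(10)E,4Z-dien-12,6α-olide | CC[Si](CC)(CC)O[C@H]1C/C(C)=C/CC/C(CO[Si](C)(C)C(C)(C)C)=C/[C@H]2OC(=O)[C@@H](C)[C@H]12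
A6 | alternative 3 | 1,2-seco precursor: 11βH-12,6α-olide with a (1Z)-2-{[(tert-butyldimethylsilyl)oxy]methyl}buta-1,3-dien-1-yl group on C6 and a (1S,3E)-4-iodo-3-methyl-1-(triethylsilyloxy)but-3-en-1-yl group on C7 | I/C=C(\C)C[C@H](O[Si](CC)(CC)CC)[C@H]1[C@H](C)C(=O)O[C@@H]1/C=C(\CO[Si](C)(C)C(C)(C)C)C=C
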